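**Plan**
1. Numbering: C1 (lactone C=O) to C24 (propenyl CH3). The retrosynthesis cuts C7–C8 (Heck) and then C14=C15 (Wittig), which gives lactone 10 (C1–C7), phosphonium salt 24 (C8–C14) and aldehyde 41 (C15–C24).
2. In the dihydropyranone the ring O–C1(=O) unit is one molecule of CO2. It sits between C2, a (Z)-vinylic carbon (nucleophilic as an alkenylboron), and C5, an allylic carbinol carbon (electrophilic as an allyl–metal terminus). Cutting C1–C2 and O–C5 therefore leaves CO2 and the achiral dienyl carbonate 7.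
3. Forward: propargyl alcohol → 7 (4 steps), then CO2 annulation closes the lactone ring (10). Evans alkylation, Stork–Zhao olefination and carboalumination give 24. Evans aldol, vinylogous Mukaiyama aldol, Sharpless epoxidation and 6-exo epoxide opening (closes the tetrahydropyran) give 41. Wittig, Heck and desilylation finish the chain.
4. Stereochemistry: C5 from the chiral Ir catalyst in the key step; C10 from the oxazolidinone alkylation; C20/C21 from the Evans syn-aldol; C19 from Felkin addition; C16/C17 from Sharpless epoxidation and invertive ring closure.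
5. Alkene geometry: 2Z precursor by trans-hydroboration, 8Z by Stork–Zhao olefination, 12E by syn-carboalumination, 14E by Wittig, 6E by Heck, 22E from crotonaldehyde.

Key step: step 5

Assumption: in step 5 the (Ra,R,R)-binaphthol N,N-bis(1-phenylethyl)phosphoramidite (L*) is taken to give the (6S)-lactone; if the catalyst shows the opposite facial preference, ent-L* is used and nothing else changes.

**Lactone fragment (C1–C7)**

Step 1
Reactants: 1 prop-2-yn-1-ol; 2 3-bromoprop-1-yne
Product: 3 hexa-2,5-diyn-1-ol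
Conditions: CuI (cat.), NaI, K2CO3, DMF, rt (1 in excess)
Reagents that add atoms: none
Why: Copper-mediated alkyne–propargyl halide coupling: the copper(I) acetylide of 1 displaces bromide at the CH2 of 2 to give the skipped diyne, and an excess of 1 suppresses a second coupling at the new terminal alkyne.

Step 2
Reactants: 3 hexa-2,5-diyn-1-ol
Product: 4 (2E)-hex-2-en-5-yn-1-ol
Conditions: LiAlH4, THF, 0 °C → rt
Reagents that add atoms: none
Why: Trans-hydroalumination of a propargylic alcohol: the alkoxyaluminate delivers hydride only to the alkyne next to the carbinol, so the (E)-allylic alcohol forms and the remote terminal alkyne stays.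

Step 3
Reactants: 4 (2E)-hex-2-en-5-yn-1-ol
Product: 6 (2E,5Z)-6-(5,5-dimethyl-1,3,2-dioxaborinan-2-yl)hexa-2,5-dien-1-ol, via O-boryl (Z)-alkenyl catecholboronate 5 (not isolated)
Conditions: catecholborane (2 equiv), [Rh(cod)Cl]2 (cat.), P(i-Pr)3, Et3N, cyclohexane, rt; then neopentyl glycol, rt; aqueous work-up
Reagents that add atoms: catecholborane (B1Oc2ccccc2O1); neopentyl glycol (OCC(C)(C)CO)
Why: Rhodium-catalysed trans-hydroboration of a terminal alkyne (through a rhodium vinylidene) places boron at the terminus cis to the chain, which fixes the (Z)-C2=C3 geometry, and exchange of catechol for neopentyl glycol gives the ester class used in copper-catalysed carboxylation while the O-boryl ether is hydrolysed on work-up.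

Step 4
Reactants: 6 (2E,5Z)-6-(5,5-dimethyl-1,3,2-dioxaborinan-2-yl)hexa-2,5-dien-1-ol
Product: 7 tert-butyl (2E,5Z)-6-(5,5-dimethyl-1,3,2-dioxaborinan-2-yl)hexa-2,5-dien-1-yl carbonate
Conditions: Boc2O, DMAP (cat.), CH2Cl2, 0 °C → rt
Reagents that add atoms: di-tert-butyl dicarbonate (CC(C)(C)OC(=O)OC(=O)OC(C)(C)C)
Why: DMAP-catalysed O-acylation of the primary allylic alcohol with Boc2O installs the allylic tert-butyl carbonate needed as the ionisable group in step 5 and leaves the boronic ester untouched.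

Step 5
Reactants: 7 tert-butyl (2E,5Z)-6-(5,5-dimethyl-1,3,2-dioxaborinan-2-yl)hexa-2,5-dien-1-yl carbonate; 8 carbon dioxide
Product: 10 (6S)-6-ethenyl-5,6-dihydro-2H-pyran-2-one, via potassium (2Z,5E)-7-[(tert-butoxycarbonyl)oxy]hepta-2,5-dienoate 9 (not isolated)
Conditions: [(IPr)CuCl] (3 mol%), KOt-Bu (1.05 equiv), CO2 (1 atm), THF, 60 °C; then [Ir(cod)Cl]2 (2 mol%), L* (4 mol%), TBD (8 mol%), rt, CO2 atmosphere kept
Reagents that add atoms: none
Why: Proposed new method: tert-butoxide turns (IPr)CuCl into (IPr)CuOt-Bu, which transmetalates the (Z)-alkenylboronate 7 with retention, CO2 inserts into the Cu–C(sp2) bond to form the C2–C1 bond and give carboxylate 9, and the Ir(I) catalyst then ionises the allylic tert-butyl carbonate to an (allyl)Ir(III) complex whose substituted terminus (C5) is attacked anti to the metal by the tethered carboxylate oxygen, which forms the O–C5 bond. The closest known reaction types are the NHC–copper-catalysed carboxylation of alkenylboronic esters with CO2 and the Ir–phosphoramidite-catalysed enantioselective allylic esterification and intramolecular allylic etherification of linear (E)-allyl carbonates; their union in one flask, with CO2 as the only source of the ring O–C(=O) unit, is new. The lactone closes in the 6-exo mode at the inner allyl terminus, the vinyl group staying outside the ring; the 8-membered alternative (attack at C7) is excluded by the branched preference of iridium and by the strain of a ring holding a (Z)-enoate and an (E)-alkene. The new stereocentre C5 is set by the chiral ligand, which differentiates the two faces of the allyl unit, since 7 is achiral. The step needs CO2 insertion to outrun C-allylation by the alkenylcopper, which the substrate secures because intramolecular C–C coupling would need a cyclobutene or a trans-cyclohexadiene, and it needs the (Z)-geometry of C2=C3 from step 3 for ring closure. The tert-butoxide set free with the leaving group is buffered by CO2 and by the boron by-product, so the base-sensitive lactone should not meet free alkoxide.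

**Central fragment (C8–C14)**

Step 6
Reactants: 11 (4S)-4-benzyl-3-propanoyl-1,3-oxazolidin-2-one; 2 3-bromoprop-1-yne
Product: 13 (4S)-4-benzyl-3-[(2R)-2-methylpent-4-ynoyl]-1,3-oxazolidin-2-one, via sodium (Z)-enolate 12 (not isolated)
Conditions: NaHMDS, THF, −78 °C; then 2, −78 → −40 °C
Reagents that add atoms: none
Why: Evans asymmetric alkylation: the chelated sodium (Z)-enolate 12 is alkylated by the reactive propargylic bromide on the face opposite to the benzyl group, which sets C10 as (R).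

Step 7
Reactants: 13 (4S)-4-benzyl-3-[(2R)-2-methylpent-4-ynoyl]-1,3-oxazolidin-2-one
Product: 14 (2R)-2-methylpent-4-yn-1-ol
Conditions: LiBH4, H2O (1 equiv), Et2O, 0 °C
Reagents that add atoms: none
Why: Reductive cleavage of the N-acyloxazolidinone with LiBH4 gives the primary alcohol and the recoverable auxiliary without touching the stereocentre or the alkyne.

Step 8
Reactants: 14 (2R)-2-methylpent-4-yn-1-ol
Product: 15 (2R)-2-methylpent-4-ynal
Conditions: Dess–Martin periodinane, NaHCO3, CH2Cl2, 0 °C → rt; used crude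
Reagents that add atoms: none
Why: Buffered Dess–Martin oxidation gives the α-branched aldehyde under non-epimerising conditions, and the volatile product is used at once.

Step 9
Reactants: 15 (2R)-2-methylpent-4-ynal; 16 ethyltriphenylphosphonium iodide
Product: 20 (2Z,4R)-2-iodo-4-methylhept-2-en-6-yne, via ethylidenetriphenylphosphorane 17 (not isolated), via (1-iodoethyl)triphenylphosphonium iodide 18 (not isolated), via (1-iodoethylidene)triphenylphosphorane 19 (not isolated)
Conditions: 16, n-BuLi, THF, rt; I2, −78 °C; NaHMDS, −20 °C; then 15, −78 °C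
Reagents that add atoms: iodine (II)
Why: Stork–Zhao-type Wittig olefination with the α-iodo ylide 19, made in the flask from 16, gives the trisubstituted (Z)-vinyl iodide (iodine cis to the chain) through the kinetically favoured cis-oxaphosphetane.

Step 10
Reactants: 20 (2Z,4R)-2-iodo-4-methylhept-2-en-6-yne
Product: 22 (2E,5R,6Z)-7-iodo-3,5-dimethylocta-2,6-dien-1-ol, via alkenyl(dimethyl)alane 21 (not isolated)
Conditions: Me3Al, Cp2ZrCl2 (0.25 equiv), CH2Cl2, 0 °C → rt; then (CH2O)n, rt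
Reagents that add atoms: trimethylaluminium (C[Al](C)C); formaldehyde from paraformaldehyde (C=O)
Why: Zirconium-catalysed syn-carboalumination of the terminal alkyne (Negishi carboalumination) puts the methyl group on the internal carbon and aluminium on the terminus, and trapping of alkenylalane 21 with formaldehyde with retention gives the (E)-trisubstituted allylic alcohol, the vinyl iodide being inert to Me3Al.

Step 11
Reactants: 22 (2E,5R,6Z)-7-iodo-3,5-dimethylocta-2,6-dien-1-ol
Product: 23 (2E,5R,6Z)-1-bromo-7-iodo-3,5-dimethylocta-2,6-diene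
Conditions: CBr4, PPh3, 2,6-lutidine, CH2Cl2, 0 °C
Reagents that add atoms: carbon tetrabromide (BrC(Br)(Br)Br)
Why: Appel bromination converts the primary allylic alcohol into the bromide by SN2 displacement of the oxyphosphonium group without allylic transposition.

Step 12
Reactants: 23 (2E,5R,6Z)-1-bromo-7-iodo-3,5-dimethylocta-2,6-diene
Product: 24 tributyl[(2E,5R,6Z)-7-iodo-3,5-dimethylocta-2,6-dien-1-yl]phosphonium bromide
Conditions: PBu3, MeCN, rt
Reagents that add atoms: tributylphosphine (CCCCP(CCCC)CCCC)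
Why: SN2 quaternisation of tributylphosphine by the primary allylic bromide gives the trialkyl allylic phosphonium salt, the ylide class known for (E)-selective Wittig reactions.

**Tetrahydropyran fragment (C15–C24)**

Step 13
Reactants: 11 (4S)-4-benzyl-3-propanoyl-1,3-oxazolidin-2-one; 25 (2E)-but-2-enal
Product: 27 (4S)-4-benzyl-3-[(2S,3R,4E)-3-hydroxy-2-methylhex-4-enoyl]-1,3-oxazolidin-2-one, via dibutylboron (Z)-enolate 26 (not isolated)
Conditions: Bu2BOTf, i-Pr2NEt, CH2Cl2, −78 → 0 °C; then 25, −78 → 0 °C; H2O2, pH 7 buffer, MeOH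
Reagents that add atoms: none
Why: Evans syn-aldol reaction: the dibutylboron (Z)-enolate 26 adds 1,2 to the enal through a Zimmerman–Traxler transition state on the face dictated by the (S)-benzyl auxiliary, which sets C20 and C21 as the (2S,3R) syn pair.

Step 14
Reactants: 27 (4S)-4-benzyl-3-[(2S,3R,4E)-3-hydroxy-2-methylhex-4-enoyl]-1,3-oxazolidin-2-one
Product: 28 (2S,3R,4E)-3-hydroxy-N-methoxy-N,2-dimethylhex-4-enamide
Conditions: MeONHMe·HCl, AlMe3, CH2Cl2, −20 → 0 °C
Reagents that add atoms: N,O-dimethylhydroxylamine hydrochloride (CNOC.Cl)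
Why: Aluminium amide transamination (Weinreb amide formation) is assisted by the free β-hydroxy group and releases the auxiliary without retro-aldol cleavage.

Step 15
Reactants: 28 (2S,3R,4E)-3-hydroxy-N-methoxy-N,2-dimethylhex-4-enamide
Product: 29 (2S,3R,4E)-N-methoxy-N,2-dimethyl-3-[(triethylsilyl)oxy]hex-4-enamide
Conditions: TESCl, imidazole, DMF, 0 °C → rt
Reagents that add atoms: chlorotriethylsilane (CC[Si](Cl)(CC)CC)
Why: Standard silylation of the secondary allylic alcohol gives the TES ether, chosen because it can later be removed by mild acid in the presence of the epoxide.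

Step 16
Reactants: 29 (2S,3R,4E)-N-methoxy-N,2-dimethyl-3-[(triethylsilyl)oxy]hex-4-enamide
Product: 30 (2S,3R,4E)-2-methyl-3-[(triethylsilyl)oxy]hex-4-enal
Conditions: DIBAL-H, THF, −78 °C
Reagents that add atoms: none
Why: DIBAL-H reduction of the Weinreb amide stops at the aldehyde through the stable chelated hemiaminal, and −78 °C avoids epimerisation of C20.

Step 17
Reactants: 31 methyl (2E)-but-2-enoate
Product: 33 tert-butyl[(1-methoxybuta-1,3-dien-1-yl)oxy]dimethylsilane, via lithium dienolate 32 (not isolated)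
Conditions: LDA, THF, DMPU, −78 °C; then TBSCl
Reagents that add atoms: tert-butyldimethylsilyl chloride (CC(C)(C)[Si](C)(C)Cl)
Why: γ-Deprotonation of the crotonate and O-silylation of dienolate 32 give the silyl dienol ether (vinylogous ketene acetal) needed as the four-carbon nucleophile.

Step 18
Reactants: 30 (2S,3R,4E)-2-methyl-3-[(triethylsilyl)oxy]hex-4-enal; 33 tert-butyl[(1-methoxybuta-1,3-dien-1-yl)oxy]dimethylsilane
Product: 34 methyl (2E,5S,6R,7R,8E)-5-hydroxy-6-methyl-7-[(triethylsilyl)oxy]deca-2,8-dienoate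
Conditions: B(C6F5)3, i-PrOH, Et2O/CH2Cl2, −78 °C
Reagents that add atoms: none
Why: Vinylogous Mukaiyama aldol reaction: the aldehyde, activated by the bulky borane, is attacked by the γ-carbon of 33 along the Felkin–Anh trajectory anti to the C21 branch, which sets C19 syn to the C20 methyl group and gives the (E)-enoate directly, isopropanol taking up the silyl group.

Step 19
Reactants: 34 methyl (2E,5S,6R,7R,8E)-5-hydroxy-6-methyl-7-[(triethylsilyl)oxy]deca-2,8-dienoate
Product: 35 (2E,5S,6R,7R,8E)-6-methyl-7-[(triethylsilyl)oxy]deca-2,8-diene-1,5-diol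
Conditions: DIBAL-H, CH2Cl2, −78 → 0 °C
Reagents that add atoms: none
Why: DIBAL-H reduces the α,β-unsaturated ester 1,2 to the (E)-allylic alcohol and does not affect the silyl ether or the alkenes.

Step 20
Reactants: 35 (2E,5S,6R,7R,8E)-6-methyl-7-[(triethylsilyl)oxy]deca-2,8-diene-1,5-diol
Product: 36 [(2S,3S)-3-[(2S,3R,4R,5E)-2-hydroxy-3-methyl-4-[(triethylsilyl)oxy]hept-5-en-1-yl]oxiran-2-yl]methanol
Conditions: Ti(Oi-Pr)4, L-(+)-diethyl tartrate, t-BuOOH, 4 Å MS, CH2Cl2, −20 °C
Reagents that add atoms: tert-butyl hydroperoxide (CC(C)(C)OO)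
Why: Sharpless asymmetric epoxidation of the primary (E)-allylic alcohol with L-(+)-diethyl tartrate delivers oxygen under reagent control to give the (2S,3S)-epoxy alcohol, which sets C16 and (before inversion) C17, the homoallylic C19 hydroxyl and the propenyl group being much less reactive.

Step 21
Reactants: 36 [(2S,3S)-3-[(2S,3R,4R,5E)-2-hydroxy-3-methyl-4-[(triethylsilyl)oxy]hept-5-en-1-yl]oxiran-2-yl]methanol
Product: 38 (1S)-1-[(2R,4S,5R,6R)-4-hydroxy-5-methyl-6-[(1E)-prop-1-en-1-yl]oxan-2-yl]ethane-1,2-diol, via desilylated epoxy triol 37 (not isolated)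
Conditions: CSA (cat.), CH2Cl2/MeOH (20:1), 0 °C → rt
Reagents that add atoms: none
Why: Acid removes the TES group and the freed C21 hydroxyl opens the epoxide at C17 with inversion in an acid-catalysed 6-exo epoxide opening (favoured over 7-endo attack at C16), which closes the 2,6-cis tetrahydropyran and leaves the C16 hydroxyl anti to the ring oxygen.

Step 22
Reactants: 38 (1S)-1-[(2R,4S,5R,6R)-4-hydroxy-5-methyl-6-[(1E)-prop-1-en-1-yl]oxan-2-yl]ethane-1,2-diol
Product: 39 tris-TBS ether of 38 (C15, C16 and C19 oxygens silylated)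
Conditions: TBSOTf, 2,6-lutidine, CH2Cl2, −78 → 0 °C
Reagents that add atoms: tert-butyldimethylsilyl trifluoromethanesulfonate (CC(C)(C)[Si](C)(C)OS(=O)(=O)C(F)(F)F)
Why: Silylation with the silyl triflate and 2,6-lutidine protects all three hydroxyl groups, including the hindered axial C19 hydroxyl.

Step 23
Reactants: 39 tris-TBS ether of 38
Product: 40 (2S)-2-[(tert-butyldimethylsilyl)oxy]-2-[(2R,4S,5S,6R)-4-[(tert-butyldimethylsilyl)oxy]-5-methyl-6-[(1E)-prop-1-en-1-yl]oxan-2-yl]ethan-1-ol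
Conditions: HF·pyridine, pyridine, THF, 0 °C
Reagents that add atoms: none
Why: Buffered HF·pyridine cleaves the unhindered primary TBS ether much faster than the two secondary ones (selective desilylation by steric differentiation).

Step 24
Reactants: 40 (2S)-2-[(tert-butyldimethylsilyl)oxy]-2-[(2R,4S,5S,6R)-4-[(tert-butyldimethylsilyl)oxy]-5-methyl-6-[(1E)-prop-1-en-1-yl]oxan-2-yl]ethan-1-ol
Product: 41 (2R)-2-[(tert-butyldimethylsilyl)oxy]-2-[(2R,4S,5S,6R)-4-[(tert-butyldimethylsilyl)oxy]-5-methyl-6-[(1E)-prop-1-en-1-yl]oxan-2-yl]acetaldehyde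
Conditions: Dess–Martin periodinane, NaHCO3, CH2Cl2, 0 °C → rt; used directly
Reagents that add atoms: none
Why: Buffered Dess–Martin oxidation gives the α-silyloxy aldehyde without epimerisation of C16, and the aldehyde is used directly.

**Assembly**

Step 25
Reactants: 24 tributyl[(2E,5R,6Z)-7-iodo-3,5-dimethylocta-2,6-dien-1-yl]phosphonium bromide; 41 (2R)-2-[(tert-butyldimethylsilyl)oxy]-2-[(2R,4S,5S,6R)-4-[(tert-butyldimethylsilyl)oxy]-5-methyl-6-[(1E)-prop-1-en-1-yl]oxan-2-yl]acetaldehyde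
Product: 43 bis-TBS C8–C24 vinyl iodide (tetrahydropyran bearing the (1S,2E,4E,7R,8Z)-1-silyloxy-9-iodo-5,7-dimethyldeca-2,4,8-trienyl chain), via phosphorus ylide 42 (not isolated)
Conditions: KOt-Bu (1.0 equiv), toluene, 0 °C; then 41, −78 °C → rt
Reagents that add atoms: none
Why: Wittig olefination with the semi-stabilised allylic tributylphosphonium ylide 42 gives the new C14=C15 bond with (E)-geometry, the low temperature and the absence of excess base protecting C16 and the vinyl iodide.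

Step 26
Reactants: 43 bis-TBS C8–C24 vinyl iodide; 10 (6S)-6-ethenyl-5,6-dihydro-2H-pyran-2-one
Product: 44 16,19-bis-O-TBS ether of the target
Conditions: Pd(OAc)2 (cat.), Bu4NCl, NaHCO3, DMF, rt → 40 °C, dark
Reagents that add atoms: none
Why: Heck reaction under phosphine-free conditions: oxidative addition to the vinyl iodide with retention, insertion into the terminal vinyl group of 10 at C7 and β-hydride elimination give the (6E,8Z)-diene, and the mild base and low temperature spare the lactone.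

Step 27
Reactants: 44 16,19-bis-O-TBS ether of the target
Product: 45 (6S)-6-[(1E,3Z,5R,7E,9E,11S)-11-hydroxy-11-[(2R,4S,5R,6R)-4-hydroxy-5-methyl-6-[(1E)-prop-1-en-1-yl]oxan-2-yl]-3,5,7-trimethylundeca-1,3,7,9-tetraen-1-yl]-5,6-dihydro-2H-pyran-2-one
Conditions: HF·pyridine, pyridine, THF, 0 °C → rt
Reagents that add atoms: none
Why: Buffered fluoride desilylation removes both TBS ethers and leaves the base-sensitive lactone and the acid-sensitive dienylic C16 carbinol intact.

**Compound list**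
1 | prop-2-yn-1-ol | C#CCO | starting material
2 | 3-bromoprop-1-yne | C#CCBr | starting material
3 | hexa-2,5-diyn-1-ol | C#CCC#CCO | intermediate
4 | (2E)-hex-2-en-5-yn-1-ol | C#CC/C=C/CO | intermediate
5 | O-boryl (Z)-alkenyl catecholboronate: 2-[(1Z,4E)-6-(1,3,2-benzodioxaborol-2-yloxy)hexa-1,4-dien-1-yl]-1,3,2-benzodioxaborole | O(C/C=C/C/C=C\B1Oc2ccccc2O1)B1Oc2ccccc2O1 | intermediate
6 | (2E,5Z)-6-(5,5-dimethyl-1,3,2-dioxaborinan-2-yl)hexa-2,5-dien-1-ol | OC/C=C/C/C=C\B1OCC(C)(C)CO1 | intermediate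
7 | tert-butyl (2E,5Z)-6-(5,5-dimethyl-1,3,2-dioxaborinan-2-yl)hexa-2,5-dien-1-yl carbonate | CC(C)(C)OC(=O)OC/C=C/C/C=C\B1OCC(C)(C)CO1 | intermediate
8 | carbon dioxide | O=C=O | starting material
9 | potassium (2Z,5E)-7-[(tert-butoxycarbonyl)oxy]hepta-2,5-dienoate | CC(C)(C)OC(=O)OC/C=C/C/C=C\C(=O)[O-].[K+] | intermediate
10 | (6S)-6-ethenyl-5,6-dihydro-2H-pyran-2-one | C=C[C@@H]1CC=CC(=O)O1 | intermediate
11 | (4S)-4-benzyl-3-propanoyl-1,3-oxazolidin-2-one | CCC(=O)N1C(=O)OC[C@@H]1Cc1ccccc1 | starting material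
12 | sodium (Z)-enolate of 11 | C/C=C(\[O-])N1C(=O)OC[C@@H]1Cc1ccccc1.[Na+] | intermediate
13 | (4S)-4-benzyl-3-[(2R)-2-methylpent-4-ynoyl]-1,3-oxazolidin-2-one | C#CC[C@@H](C)C(=O)N1C(=O)OC[C@@H]1Cc1ccccc1 | intermediate
14 | (2R)-2-methylpent-4-yn-1-ol | C#CC[C@@H](C)CO | intermediate
15 | (2R)-2-methylpent-4-ynal | C#CC[C@@H](C)C=O | intermediate
16 | ethyltriphenylphosphonium iodide | CC[P+](c1ccccc1)(c1ccccc1)c1ccccc1.[I-] | starting material
17 | ethylidenetriphenylphosphorane | CC=P(c1ccccc1)(c1ccccc1)c1ccccc1 | intermediate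
18 | (1-iodoethyl)triphenylphosphonium iodide (racemic) | CC(I)[P+](c1ccccc1)(c1ccccc1)c1ccccc1.[I-] | intermediate
19 | (1-iodoethylidene)triphenylphosphorane | CC(I)=P(c1ccccc1)(c1ccccc1)c1ccccc1 | intermediate
20 | (2Z,4R)-2-iodo-4-methylhept-2-en-6-yne | C#CC[C@@H](C)/C=C(C)\I | intermediate
21 | [(1E,4R,5Z)-6-iodo-2,4-dimethylhepta-1,5-dien-1-yl]dimethylalane | C[Al](C)/C=C(\C)C[C@@H](C)/C=C(C)\I | intermediate
22 | (2E,5R,6Z)-7-iodo-3,5-dimethylocta-2,6-dien-1-ol | OC/C=C(\C)C[C@@H](C)/C=C(C)\I | intermediate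
23 | (2E,5R,6Z)-1-bromo-7-iodo-3,5-dimethylocta-2,6-diene | BrC/C=C(\C)C[C@@H](C)/C=C(C)\I | intermediate
24 | tributyl[(2E,5R,6Z)-7-iodo-3,5-dimethylocta-2,6-dien-1-yl]phosphonium bromide | CCCC[P+](CCCC)(CCCC)C/C=C(\C)C[C@@H](C)/C=C(C)\I.[Br-] | intermediate
25 | (2E)-but-2-enal | C/C=C/C=O | starting material
26 | dibutylboron (Z)-enolate of 11 | CCCCB(CCCC)O/C(=C\C)N1C(=O)OC[C@@H]1Cc1ccccc1 | intermediate
27 | (4S)-4-benzyl-3-[(2S,3R,4E)-3-hydroxy-2-methylhex-4-enoyl]-1,3-oxazolidin-2-one | C/C=C/[C@@H](O)[C@H](C)C(=O)N1C(=O)OC[C@@H]1Cc1ccccc1 | intermediate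
28 | (2S,3R,4E)-3-hydroxy-N-methoxy-N,2-dimethylhex-4-enamide | C/C=C/[C@@H](O)[C@H](C)C(=O)N(C)OC | intermediate
29 | (2S,3R,4E)-N-methoxy-N,2-dimethyl-3-[(triethylsilyl)oxy]hex-4-enamide | C/C=C/[C@@H](O[Si](CC)(CC)CC)[C@H](C)C(=O)N(C)OC | intermediate
30 | (2S,3R,4E)-2-methyl-3-[(triethylsilyl)oxy]hex-4-enal | C/C=C/[C@@H](O[Si](CC)(CC)CC)[C@H](C)C=O | intermediate
31 | methyl (2E)-but-2-enoate | C/C=C/C(=O)OC | starting material
32 | lithium 1-methoxybuta-1,3-dien-1-olate | C=CC=C([O-])OC.[Li+] | intermediate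
33 | tert-butyl[(1-methoxybuta-1,3-dien-1-yl)oxy]dimethylsilane (mixture of ketene acetal geometries, used as such) | C=CC=C(OC)O[Si](C)(C)C(C)(C)C | intermediate
34 | methyl (2E,5S,6R,7R,8E)-5-hydroxy-6-methyl-7-[(triethylsilyl)oxy]deca-2,8-dienoate | C/C=C/[C@@H](O[Si](CC)(CC)CC)[C@H](C)[C@@H](O)C/C=C/C(=O)OC | intermediate
35 | (2E,5S,6R,7R,8E)-6-methyl-7-[(triethylsilyl)oxy]deca-2,8-diene-1,5-diol | C/C=C/[C@@H](O[Si](CC)(CC)CC)[C@H](C)[C@@H](O)C/C=C/CO | intermediate
36 | [(2S,3S)-3-[(2S,3R,4R,5E)-2-hydroxy-3-methyl-4-[(triethylsilyl)oxy]hept-5-en-1-yl]oxiran-2-yl]methanol | C/C=C/[C@@H](O[Si](CC)(CC)CC)[C@H](C)[C@@H](O)C[C@@H]1O[C@H]1CO | intermediate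
37 | [(2S,3S)-3-[(2S,3R,4R,5E)-2,4-dihydroxy-3-methylhept-5-en-1-yl]oxiran-2-yl]methanol | C/C=C/[C@@H](O)[C@H](C)[C@@H](O)C[C@@H]1O[C@H]1CO | intermediate
38 | (1S)-1-[(2R,4S,5R,6R)-4-hydroxy-5-methyl-6-[(1E)-prop-1-en-1-yl]oxan-2-yl]ethane-1,2-diol | C/C=C/[C@H]1O[C@@H]([C@@H](O)CO)C[C@H](O)[C@H]1C | intermediate
39 | tert-butyl{[(2R,4S,5S,6R)-2-[(1S)-1,2-bis[(tert-butyldimethylsilyl)oxy]ethyl]-5-methyl-6-[(1E)-prop-1-en-1-yl]oxan-4-yl]oxy}dimethylsilane | C/C=C/[C@H]1O[C@@H]([C@@H](O[Si](C)(C)C(C)(C)C)CO[Si](C)(C)C(C)(C)C)C[C@H](O[Si](C)(C)C(C)(C)C)[C@H]1C | intermediate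
40 | (2S)-2-[(tert-butyldimethylsilyl)oxy]-2-[(2R,4S,5S,6R)-4-[(tert-butyldimethylsilyl)oxy]-5-methyl-6-[(1E)-prop-1-en-1-yl]oxan-2-yl]ethan-1-ol | C/C=C/[C@H]1O[C@@H]([C@@H](O[Si](C)(C)C(C)(C)C)CO)C[C@H](O[Si](C)(C)C(C)(C)C)[C@H]1C | intermediate
41 | (2R)-2-[(tert-butyldimethylsilyl)oxy]-2-[(2R,4S,5S,6R)-4-[(tert-butyldimethylsilyl)oxy]-5-methyl-6-[(1E)-prop-1-en-1-yl]oxan-2-yl]acetaldehyde | C/C=C/[C@H]1O[C@@H]([C@@H](O[Si](C)(C)C(C)(C)C)C=O)C[C@H](O[Si](C)(C)C(C)(C)C)[C@H]1C | intermediate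
42 | tributyl[(2E,5R,6Z)-7-iodo-3,5-dimethylocta-2,6-dien-1-ylidene]phosphorane | CCCCP(CCCC)(CCCC)=C/C=C(\C)C[C@@H](C)/C=C(C)\I | intermediate
43 | tert-butyl{[(2R,4S,5S,6R)-2-[(1S,2E,4E,7R,8Z)-1-[(tert-butyldimethylsilyl)oxy]-9-iodo-5,7-dimethyldeca-2,4,8-trien-1-yl]-5-methyl-6-[(1E)-prop-1-en-1-yl]oxan-4-yl]oxy}dimethylsilane | C/C=C/[C@H]1O[C@@H]([C@@H](O[Si](C)(C)C(C)(C)C)/C=C/C=C(\C)C[C@@H](C)/C=C(C)\I)C[C@H](O[Si](C)(C)C(C)(C)C)[C@H]1C | intermediate
44 | (6S)-6-[(1E,3Z,5R,7E,9E,11S)-11-[(tert-butyldimethylsilyl)oxy]-11-[(2R,4S,5S,6R)-4-[(tert-butyldimethylsilyl)oxy]-5-methyl-6-[(1E)-prop-1-en-1-yl]oxan-2-yl]-3,5,7-trimethylundeca-1,3,7,9-tetraen-1-yl]-5,6-dihydro-2H-pyran-2-one | C/C=C/[C@H]1O[C@@H]([C@@H](O[Si](C)(C)C(C)(C)C)/C=C/C=C(\C)C[C@@H](C)/C=C(C)\C=C\[C@@H]2CC=CC(=O)O2)C[C@H](O[Si](C)(C)C(C)(C)C)[C@H]1C | intermediate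
45 | (6S)-6-[(1E,3Z,5R,7E,9E,11S)-11-hydroxy-11-[(2R,4S,5R,6R)-4-hydroxy-5-methyl-6-[(1E)-prop-1-en-1-yl]oxan-2-yl]-3,5,7-trimethylundeca-1,3,7,9-tetraen-1-yl]-5,6-dihydro-2H-pyran-2-one | C/C=C/[C@H]1O[C@@H]([C@@H](O)/C=C/C=C(\C)C[C@@H](C)/C=C(C)\C=C\[C@@H]2CC=CC(=O)O2)C[C@H](O)[C@H]1C | target

**Summary**
Total step count: 27. Longest linear sequence: 14 steps (11 → 45 through steps 13–16 and 18–27).

**Steps most likely to fail**

1. Step 5 (proposed new method). The relay may fail if protodeboronation or C-allylation of the alkenylcopper outruns CO2 insertion. It may also fail if the allyl–iridium intermediate loses a proton to give a triene, or if the lactone re-ionises and loses enantiomeric purity. The fallback uses known reactions only, sets out from 4 and comes back at 10. The dianion of 4 (n-BuLi, THF, −78 °C) is carboxylated with CO2 to give (5E)-7-hydroxyhept-5-en-2-ynoic acid F1. Lindlar semi-hydrogenation of the ynoic acid gives (2Z,5E)-7-hydroxyhepta-2,5-dienoic acid F2. Enantioselective dehydrative intramolecular allylation of the acid by the allylic alcohol, with a CpRu(II)/chiral picolinic-acid-type catalyst (the asymmetric Tsuji–Trost-type lactonisation of ω-carboxy (E)-allylic alcohols), closes 10.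

2. Step 18. Facial selectivity may be poor because Felkin control is opposed by the 1,3-anti preference of the β-silyloxy group, and the allylic silyl ether may ionise under the Lewis acid. The fallback sets C19 by chelate-controlled reduction instead, sets out from 28 and comes back at 38.
   - Addition of the lithium enolate of ethyl acetate to 28 gives ethyl (4S,5R,6E)-5-hydroxy-4-methyl-3-oxooct-6-enoate F3.
   - Narasaka–Prasad reduction (Et2BOMe, NaBH4) gives the syn-diol ethyl (3S,4R,5R,6E)-3,5-dihydroxy-4-methyloct-6-enoate F4.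
   - 2,2-Dimethoxypropane/PPTS gives the acetonide ethyl 2-[(4S,5R,6R)-2,2,5-trimethyl-6-[(1E)-prop-1-en-1-yl]-1,3-dioxan-4-yl]acetate F5.
   - DIBAL-H at −78 °C gives 2-[(4S,5R,6R)-2,2,5-trimethyl-6-[(1E)-prop-1-en-1-yl]-1,3-dioxan-4-yl]acetaldehyde F6.
   - Wittig reaction with Ph3P=CHCO2Et gives ethyl (2E)-4-[(4S,5R,6R)-2,2,5-trimethyl-6-[(1E)-prop-1-en-1-yl]-1,3-dioxan-4-yl]but-2-enoate F7.
   - DIBAL-H gives (2E)-4-[(4S,5R,6R)-2,2,5-trimethyl-6-[(1E)-prop-1-en-1-yl]-1,3-dioxan-4-yl]but-2-en-1-ol F8.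
   - Sharpless epoxidation with L-(+)-diethyl tartrate gives [(2S,3S)-3-{[(4S,5R,6R)-2,2,5-trimethyl-6-[(1E)-prop-1-en-1-yl]-1,3-dioxan-4-yl]methyl}oxiran-2-yl]methanol F9.
   - CSA in MeOH removes the acetonide (giving 37 in the flask) and the 6-exo epoxide opening gives 38.

3. Step 26. Pd(0) may ionise the allylic C–O bond of the lactone, and palladium hydride may migrate double bonds or erode the 8Z geometry. The fallback forms the C7–C8 bond by cross-coupling of a preformed alkenylboron, sets out from 10 and comes back at 44. Cross-metathesis of 10 with vinylboronic acid pinacol ester (Grubbs second-generation catalyst) gives (6S)-6-[(E)-2-(4,4,5,5-tetramethyl-1,3,2-dioxaborolan-2-yl)ethenyl]-5,6-dihydro-2H-pyran-2-one F10. Suzuki–Miyaura coupling of the boronate with 43 (Pd(PPh3)4, TlOEt, THF/H2O, rt) gives 44.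

**Further compounds**
F1 | step 5 | (5E)-7-hydroxyhept-5-en-2-ynoic acid | OC/C=C/CC#CC(=O)O
F2 | step 5 | (2Z,5E)-7-hydroxyhepta-2,5-dienoic acid | OC/C=C/C/C=C\C(=O)O
F3 | step 18 | ethyl (4S,5R,6E)-5-hydroxy-4-methyl-3-oxooct-6-enoate | C/C=C/[C@@H](O)[C@H](C)C(=O)CC(=O)OCC
F4 | step 18 | ethyl (3S,4R,5R,6E)-3,5-dihydroxy-4-methyloct-6-enoate | C/C=C/[C@@H](O)[C@H](C)[C@@H](O)CC(=O)OCC
F5 | step 18 | ethyl 2-[(4S,5R,6R)-2,2,5-trimethyl-6-[(1E)-prop-1-en-1-yl]-1,3-dioxan-4-yl]acetate | C/C=C/[C@H]1OC(C)(C)O[C@@H](CC(=O)OCC)[C@H]1C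
F6 | step 18 | 2-[(4S,5R,6R)-2,2,5-trimethyl-6-[(1E)-prop-1-en-1-yl]-1,3-dioxan-4-yl]acetaldehyde | C/C=C/[C@H]1OC(C)(C)O[C@@H](CC=O)[C@H]1C
F7 | step 18 | ethyl (2E)-4-[(4S,5R,6R)-2,2,5-trimethyl-6-[(1E)-prop-1-en-1-yl]-1,3-dioxan-4-yl]but-2-enoate | C/C=C/[C@H]1OC(C)(C)O[C@@H](C/C=C/C(=O)OCC)[C@H]1C
F8 | step 18 | (2E)-4-[(4S,5R,6R)-2,2,5-trimethyl-6-[(1E)-prop-1-en-1-yl]-1,3-dioxan-4-yl]but-2-en-1-ol | C/C=C/[C@H]1OC(C)(C)O[C@@H](C/C=C/CO)[C@H]1C
F9 | step 18 | [(2S,3S)-3-{[(4S,5R,6R)-2,2,5-trimethyl-6-[(1E)-prop-1-en-1-yl]-1,3-dioxan-4-yl]methyl}oxiran-2-yl]methanol | C/C=C/[C@H]1OC(C)(C)O[C@@H](C[C@@H]2O[C@H]2CO)[C@H]1C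
F10 | step 26 | (6S)-6-[(E)-2-(4,4,5,5-tetramethyl-1,3,2-dioxaborolan-2-yl)ethenyl]-5,6-dihydro-2H-pyran-2-one | CC1(C)OB(/C=C/[C@@H]2CC=CC(=O)O2)OC1(C)C
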